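**Plan**
- Retrosynthesis cuts the angelate C–O bond first, then the two quinone ring bonds C(=O)–C(CH3) and C(=O)–C(OCH3). This removes the whole CH3C=C(OCH3) edge as 1-methoxypropyne and leaves a 3-alkenylcyclobut-3-ene-1,2-dione. Further cuts: four-membered ring to vinyl carbon (vinyllithium + diisopropyl squarate), the trisubstituted C=C (cross-metathesis), and the carbinol–CH2 bond (allylboration of 2-bromoacrolein).
- Enabling feature: the ring atoms O=C–C(branch)=CH–C=O of the quinone (both carbonyl carbons and the two sp2 carbons between them) are a cyclobutenedione with its C(=O)–C(=O) bond opened. That bond is a temporary bond, cleaved by monovalent cobalt to a five-membered metallacycle. The other two ring atoms are an ynol ether at the alkyne oxidation level.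
- Forward: the C8 chain is built (steps 1–4), the four-membered ring is attached and unveiled (steps 5–6), cobalt is inserted (step 7), and the quinone ring arises last by alkyne insertion (step 9), followed by desilylation and acylation.
- Stereochemistry: the single stereocenter (S) is set by reagent-controlled Brown allylboration in step 2 and no bond to it is broken afterwards. The Z alkene of the ester comes from angelic acid and is kept by a mixed-anhydride acylation.

Key step: step 9

Remark: complex 14 is taken to be the six-coordinate chloro(pyridine) species with neutral dimethylglyoxime; in the SMILES of the cobalt complexes each dative bond is written with formal charges. Compounds 10 and 11 are epimer mixtures at ring carbons that become sp2 in step 6.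

**Step 1**
Reactants: 1 acrolein
Product: 2 2-bromoprop-2-enal
Conditions: Br2, CH2Cl2, −78 °C to 0 °C; then Et3N, 0 °C; distilled and used fresh
Reagents that add atoms: bromine, BrBr
Why: Bromine addition to the enal followed by E1cB loss of HBr (bromination–dehydrobromination) should give the α-bromo enal.

**Step 2**
Reactants: 2 2-bromoprop-2-enal
Product: 4 (3S)-2-bromohexa-1,5-dien-3-ol, via diisopinocampheylborinate ester 3 (not isolated)
Conditions: (−)-Ipc2B(allyl) (1 M in pentane), Et2O, −78 °C; then NaOH, H2O2, 0 °C to rt
Reagents that add atoms: (−)-B-allyldiisopinocampheylborane, C=CCB([C@@H]1C[C@@H]2C[C@@H](C2(C)C)[C@H]1C)[C@@H]1C[C@@H]2C[C@@H](C2(C)C)[C@H]1C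
Why: Brown asymmetric allylboration through a chair Zimmerman–Traxler transition state, in which the isopinocampheyl groups from (+)-α-pinene direct allyl transfer to the aldehyde face that should give the (S)-carbinol (the sense known for benzaldehyde, the bromovinyl group taking the place of phenyl); oxidative work-up frees the alcohol.

**Step 3**
Reactants: 4 (3S)-2-bromohexa-1,5-dien-3-ol; 5 2-methylbut-2-ene
Product: 6 (3S)-2-bromo-6-methylhepta-1,5-dien-3-ol
Conditions: second-generation Grubbs catalyst RuCl2(=CHPh)(H2IMes)(PCy3) (5 mol %), 5 (large excess), CH2Cl2, 40 °C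
Reagents that add atoms: none
Why: Olefin cross-metathesis with excess 2-methylbut-2-ene should turn the monosubstituted alkene into the trisubstituted one, while the electron-poor, geminally disubstituted bromoalkene stays inert and the stereocenter is untouched.

**Step 4**
Reactants: 6 (3S)-2-bromo-6-methylhepta-1,5-dien-3-ol
Product: 7 tert-butyl{[(3S)-2-bromo-6-methylhepta-1,5-dien-3-yl]oxy}dimethylsilane
Conditions: TBSCl, imidazole, DMF, rt
Reagents that add atoms: tert-butylchlorodimethylsilane, CC(C)(C)[Si](C)(C)Cl
Why: Standard silylation of a secondary alcohol gives an ether that tolerates the organolithium, hydride, brief acid and Lewis acid of steps 5–9.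

**Step 5**
Reactants: 7 tert-butyl{[(3S)-2-bromo-6-methylhepta-1,5-dien-3-yl]oxy}dimethylsilane; 8 diisopropyl squarate
Product: 10 4-[(3S)-3-(tert-butyldimethylsilyloxy)-6-methylhepta-1,5-dien-2-yl]-4-hydroxy-2,3-di(propan-2-yloxy)cyclobut-2-en-1-one, via vinyllithium 9 (not isolated)
Conditions: t-BuLi (2.1 equiv), Et2O, −78 °C; then 8, THF, −78 °C; aq. NH4Cl at −78 °C
Reagents that add atoms: none
Why: Bromine–lithium exchange and 1,2-addition of the vinyllithium to one of the two equivalent carbonyl groups of the squarate; the low temperature suppresses allene-forming β-elimination and silyl migration, and the new ring carbinol center (both epimers) is erased in step 6.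

**Step 6**
Reactants: 10 the hydroxycyclobutenone of step 5
Product: 12 3-[(3S)-3-(tert-butyldimethylsilyloxy)-6-methylhepta-1,5-dien-2-yl]cyclobut-3-ene-1,2-dione, via cyclobutenediol 11 (not isolated)
Conditions: i-Bu2AlH (2.5 equiv), CH2Cl2, −78 °C; then 2 M aq. HCl, THF, 0 °C, short contact time
Reagents that add atoms: water, O
Why: 1,2-Reduction of the vinylogous ester carbonyl followed by two successive Stork–Danheiser-type allylic transpositions (ionization of each carbinol, capture of the oxocarbenium ion by water, loss of propan-2-ol) should funnel all diastereomers of the diol into the one achiral ring with the alkenyl group and H on adjacent carbons.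

**Step 7**
Reactants: 12 the cyclobutenedione of step 6
Product: 14 chloro(dimethylglyoxime)(pyridine)cobalt metallacycle (3-alkenyl-1-cobaltacyclopent-3-ene-2,5-dione, trivalent cobalt), via bis(triphenylphosphine) maleoylcobalt chloride 13 (not isolated)
Conditions: ClCo(PPh3)3 (1.05 equiv), benzene, rt, N2; then dimethylglyoxime, pyridine, rt
Reagents that add atoms: chlorotris(triphenylphosphine)cobalt, Cl[Co-3]([P+](c1ccccc1)(c1ccccc1)c1ccccc1)([P+](c1ccccc1)(c1ccccc1)c1ccccc1)[P+](c1ccccc1)(c1ccccc1)c1ccccc1; dimethylglyoxime, CC(=NO)C(C)=NO; pyridine, c1ccncc1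
Why: Oxidative addition of monovalent cobalt into the strained C(=O)–C(=O) bond (C–C bond activation of a cyclobutenedione) gives the maleoylcobalt metallacycle, and ligand exchange gives the stable, chromatographable dimethylglyoxime complex that is the more reactive form toward alkynes.

**Step 8**
Reactants: 15 chloroacetaldehyde dimethyl acetal
Product: 17 1-methoxyprop-1-yne, via sodium methoxyacetylide 16 (not isolated)
Conditions: NaNH2 (3 equiv), liquid NH3, −33 °C; then MeI, −33 °C; distillation
Reagents that add atoms: iodomethane, CI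
Why: Twofold base-induced elimination (loss of methanol, then of HCl) and deprotonation give the alkoxyacetylide, whose C-methylation is the standard preparation of 1-alkoxy-1-alkynes.

**Step 9**
Reactants: 14 the cobalt metallacycle of step 7; 17 1-methoxyprop-1-yne
Product: 18 5-[(3S)-3-(tert-butyldimethylsilyloxy)-6-methylhepta-1,5-dien-2-yl]-3-methoxy-2-methylcyclohexa-2,5-diene-1,4-dione
Conditions: SnCl4 (1 equiv, precomplexed with 14), ClCH2CH2Cl, −30 °C; then 17 (3 equiv) added slowly, −30 °C to rt
Reagents that add atoms: none
Why: The Lewis acid should bind the acyl oxygen remote from the branch (the less hindered and more basic one, being the end of the linear O=C–CH=C–C=CH2 path); the nucleophilic methyl-bearing carbon of the ynol ether then bonds to that acyl carbon as the alkyne inserts into its Co–C bond, the methoxy-bearing carbon goes to cobalt, and C–C reductive elimination with the second acyl group releases the quinone and monovalent cobalt. The closest known reaction type is the quinone synthesis from maleoyl- and phthaloylcobalt complexes (made from cyclobutenediones) and alkynes, including its Lewis acid-promoted regioselective form with terminal alkynes. The six-membered quinone ring closes by reductive elimination from a seven-membered cobaltacycle, so the two alkyne carbons are in effect inserted into the former C(=O)–C(=O) bond of the four-membered ring, a net [4+2] union of the four-carbon maleoyl unit and the alkyne. No stereocenter is formed and the carbinol center is not touched. The step needs regioselectivity (methyl carbon to the acyl group next to the ring CH, methoxy carbon to the acyl group next to the branch), which the polarization of the ynol ether and the electronic and steric difference between the two acyl groups, enlarged by the bulky silyl ether on the branch, should secure; it also needs chemoselectivity for the alkyne over the two side-chain alkenes, which do not insert into the metallacycle.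

**Step 10**
Reactants: 18 the silyl-protected quinone of step 9
Product: 19 5-[(3S)-3-hydroxy-6-methylhepta-1,5-dien-2-yl]-3-methoxy-2-methylcyclohexa-2,5-diene-1,4-dione
Conditions: 48% aq. HF, MeCN, 0 °C to rt
Reagents that add atoms: none
Why: Fluoride-driven cleavage of the Si–O bond under acidic conditions, which a quinone tolerates where basic fluoride sources would not be safe.

**Step 11**
Reactants: 19 the quinone alcohol of step 10; 20 angelic acid
Product: 22 (3S)-2-(5-methoxy-4-methyl-3,6-dioxocyclohexa-1,4-dien-1-yl)-6-methylhepta-1,5-dien-3-yl (2Z)-2-methylbut-2-enoate, via angelic 2,4,6-trichlorobenzoic anhydride 21 (not isolated)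
Conditions: 20, 2,4,6-trichlorobenzoyl chloride, Et3N (1 equiv), toluene, rt; then 19, toluene, 75 °C
Reagents that add atoms: none
Why: Yamaguchi-type mixed-anhydride esterification without a nucleophilic catalyst should transfer the angeloyl group without Z to E isomerization, with the amine used up before the quinone is added; the C–O bond at the stereocenter is not broken, so the configuration is retained.

**Compound list**
1 | acrolein | C=CC=O | starting material
2 | 2-bromoprop-2-enal | C=C(Br)C=O | intermediate
3 | (3S)-2-bromohexa-1,5-dien-3-yl diisopinocampheylborinate | C=C(Br)[C@H](CC=C)OB([C@@H]1C[C@@H]2C[C@@H](C2(C)C)[C@H]1C)[C@@H]1C[C@@H]2C[C@@H](C2(C)C)[C@H]1C | intermediate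
4 | (3S)-2-bromohexa-1,5-dien-3-ol | C=C(Br)[C@H](CC=C)O | intermediate
5 | 2-methylbut-2-ene | CC=C(C)C | starting material
6 | (3S)-2-bromo-6-methylhepta-1,5-dien-3-ol | C=C(Br)[C@H](CC=C(C)C)O | intermediate
7 | tert-butyl{[(3S)-2-bromo-6-methylhepta-1,5-dien-3-yl]oxy}dimethylsilane | C=C(Br)[C@H](CC=C(C)C)O[Si](C)(C)C(C)(C)C | intermediate
8 | diisopropyl squarate (3,4-di(propan-2-yloxy)cyclobut-3-ene-1,2-dione) | CC(C)OC1=C(OC(C)C)C(=O)C1=O | starting material
9 | [(3S)-3-(tert-butyldimethylsilyloxy)-6-methylhepta-1,5-dien-2-yl]lithium | [Li]C(=C)[C@H](CC=C(C)C)O[Si](C)(C)C(C)(C)C | intermediate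
10 | 4-[(3S)-3-(tert-butyldimethylsilyloxy)-6-methylhepta-1,5-dien-2-yl]-4-hydroxy-2,3-di(propan-2-yloxy)cyclobut-2-en-1-one (both epimers at C4) | C=C([C@H](CC=C(C)C)O[Si](C)(C)C(C)(C)C)C1(O)C(=O)C(OC(C)C)=C1OC(C)C | intermediate
11 | 1-[(3S)-3-(tert-butyldimethylsilyloxy)-6-methylhepta-1,5-dien-2-yl]-3,4-di(propan-2-yloxy)cyclobut-3-ene-1,2-diol (diastereomer mixture) | C=C([C@H](CC=C(C)C)O[Si](C)(C)C(C)(C)C)C1(O)C(O)C(OC(C)C)=C1OC(C)C | intermediate
12 | 3-[(3S)-3-(tert-butyldimethylsilyloxy)-6-methylhepta-1,5-dien-2-yl]cyclobut-3-ene-1,2-dione | C=C([C@H](CC=C(C)C)O[Si](C)(C)C(C)(C)C)C1=CC(=O)C1=O | intermediate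
13 | chloro-bis(triphenylphosphine) 3-alkenyl-1-cobaltacyclopent-3-ene-2,5-dione (trivalent cobalt) | C=C([C@H](CC=C(C)C)O[Si](C)(C)C(C)(C)C)C1=CC(=O)[Co-2](Cl)([P+](c2ccccc2)(c2ccccc2)c2ccccc2)([P+](c2ccccc2)(c2ccccc2)c2ccccc2)C1=O | intermediate
14 | chloro(dimethylglyoxime)(pyridine) 3-alkenyl-1-cobaltacyclopent-3-ene-2,5-dione (trivalent cobalt) | C=C([C@H](CC=C(C)C)O[Si](C)(C)C(C)(C)C)C1=CC(=O)[Co-3]2(Cl)([n+]3ccccc3)([N+](O)=C(C)C(C)=[N+]2O)C1=O | intermediate
15 | chloroacetaldehyde dimethyl acetal | ClCC(OC)OC | starting material
16 | sodium methoxyacetylide | [Na]C#COC | intermediate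
17 | 1-methoxyprop-1-yne | CC#COC | intermediate
18 | 5-[(3S)-3-(tert-butyldimethylsilyloxy)-6-methylhepta-1,5-dien-2-yl]-3-methoxy-2-methylcyclohexa-2,5-diene-1,4-dione | C=C([C@H](CC=C(C)C)O[Si](C)(C)C(C)(C)C)C1=CC(=O)C(C)=C(OC)C1=O | intermediate
19 | 5-[(3S)-3-hydroxy-6-methylhepta-1,5-dien-2-yl]-3-methoxy-2-methylcyclohexa-2,5-diene-1,4-dione | C=C([C@H](CC=C(C)C)O)C1=CC(=O)C(C)=C(OC)C1=O | intermediate
20 | angelic acid ((2Z)-2-methylbut-2-enoic acid) | C/C=C(/C)C(=O)O | starting material
21 | angelic 2,4,6-trichlorobenzoic anhydride | C/C=C(/C)C(=O)OC(=O)c1c(Cl)cc(Cl)cc1Cl | intermediate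
22 | (3S)-2-(5-methoxy-4-methyl-3,6-dioxocyclohexa-1,4-dien-1-yl)-6-methylhepta-1,5-dien-3-yl (2Z)-2-methylbut-2-enoate | C=C(C1=CC(=O)C(C)=C(OC)C1=O)[C@H](CC=C(C)C)OC(=O)/C(C)=C\C | target

**Step count**
Total: 11 steps. Longest linear sequence: 10 steps (steps 1–7 and 9–11); step 8 is a one-step branch.

**Steps most likely to fail**

Step 9. The risk is leakage of the insertion into the reverse orientation (methyl and methoxy exchanged on the ring), together with Lewis acid-induced oligomerization or hydration of the ynol ether before it inserts.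
Fallback, from 7 back to 18: Sonogashira coupling of 7 with ethynyltrimethylsilane (Pd(PPh3)2Cl2, CuI, Et3N) should give the silylated enyne F1, and K2CO3 in MeOH the terminal enyne F2. Its lithium acetylide (n-BuLi, THF, −78 °C) is added to dimethyl squarate to give the 4-alkynyl-4-hydroxy-2,3-dimethoxycyclobutenone F3, which is capped as its trimethylsilyl ether F4 (TMSCl, Et3N). Methyllithium at −78 °C, then trifluoroacetic anhydride and aqueous NaHCO3 (Stork–Danheiser-type transposition with loss of methanol), should give the 2-methoxy-3-methyl-4-silyloxycyclobutenone F5. K2CO3 in MeOH at 0 °C then frees the 4-hydroxycyclobutenone F6. Heating F6 in toluene at 110 °C (Moore rearrangement: ring opening to the enynyl ketene, six-membered ring closure, hydrogen transfer from the hydroxyl group) should give 18, with the substituent pattern fixed by the order of the two additions rather than by an insertion preference.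

Step 6. The risk is that the acid treatment cannot be stopped cleanly: loss of the silyl ether, addition of water to the free ring CH position of the very electrophilic monosubstituted dione, or its oligomerization during the double transposition.
Fallback, from 7 back to 12: the vinyllithium 9, made as in step 5, is quenched with Bu3SnCl to give the vinylstannane F7. 3-Chlorocyclobut-3-ene-1,2-dione F8 is made from semisquaric acid with oxalyl chloride and catalytic DMF. Stille coupling of F7 with F8 (Pd2(dba)3, tri(2-furyl)phosphine, CuI, THF, rt) should give 12 under neutral conditions, with no hydride and no aqueous acid.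

Step 11. The risk is slow acylation of the hindered carbinol next to the quinone, so that prolonged heating allows base-induced degradation of the quinone and Z to E drift of the acyl donor.
Fallback, from 12 to 22: the order of the endgame is changed so that the ester is made before the quinone exists. Desilylation of 12 (aq. HF, MeCN) gives the hydroxy dione F9, which is acylated with preformed, filtered anhydride 21 in toluene to give the dione angelate F10. ClCo(PPh3)3 gives the bis(phosphine) metallacycle F11 (not isolated), and dimethylglyoxime with pyridine the complex F12. Insertion of 17 under the conditions of step 9 then delivers 22 directly in a base-free last step.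

**Further compounds**
F1 | step 9 | tert-butyldimethyl{[(3S)-6-methyl-2-[(trimethylsilyl)ethynyl]hepta-1,5-dien-3-yl]oxy}silane | C=C(C#C[Si](C)(C)C)[C@H](CC=C(C)C)O[Si](C)(C)C(C)(C)C
F2 | step 9 | tert-butyl{[(3S)-2-ethynyl-6-methylhepta-1,5-dien-3-yl]oxy}dimethylsilane | C=C(C#C)[C@H](CC=C(C)C)O[Si](C)(C)C(C)(C)C
F3 | step 9 | 4-{(3S)-3-(tert-butyldimethylsilyloxy)-6-methyl-2-methylidenehept-5-en-1-ynyl}-4-hydroxy-2,3-dimethoxycyclobut-2-en-1-one | C=C(C#CC1(O)C(=O)C(OC)=C1OC)[C@H](CC=C(C)C)O[Si](C)(C)C(C)(C)C
F4 | step 9 | trimethylsilyl ether of F3 | C=C(C#CC1(O[Si](C)(C)C)C(=O)C(OC)=C1OC)[C@H](CC=C(C)C)O[Si](C)(C)C(C)(C)C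
F5 | step 9 | 4-{(3S)-3-(tert-butyldimethylsilyloxy)-6-methyl-2-methylidenehept-5-en-1-ynyl}-2-methoxy-3-methyl-4-(trimethylsilyloxy)cyclobut-2-en-1-one | C=C(C#CC1(O[Si](C)(C)C)C(=O)C(OC)=C1C)[C@H](CC=C(C)C)O[Si](C)(C)C(C)(C)C
F6 | step 9 | 4-{(3S)-3-(tert-butyldimethylsilyloxy)-6-methyl-2-methylidenehept-5-en-1-ynyl}-4-hydroxy-2-methoxy-3-methylcyclobut-2-en-1-one | C=C(C#CC1(O)C(=O)C(OC)=C1C)[C@H](CC=C(C)C)O[Si](C)(C)C(C)(C)C
F7 | step 6 | tert-butyldimethyl{[(3S)-6-methyl-2-(tributylstannyl)hepta-1,5-dien-3-yl]oxy}silane | C=C([Sn](CCCC)(CCCC)CCCC)[C@H](CC=C(C)C)O[Si](C)(C)C(C)(C)C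
F8 | step 6 | 3-chlorocyclobut-3-ene-1,2-dione | O=C1C=C(Cl)C1=O
F9 | step 11 | 3-[(3S)-3-hydroxy-6-methylhepta-1,5-dien-2-yl]cyclobut-3-ene-1,2-dione | C=C([C@H](CC=C(C)C)O)C1=CC(=O)C1=O
F10 | step 11 | (3S)-2-(3,4-dioxocyclobut-1-en-1-yl)-6-methylhepta-1,5-dien-3-yl (2Z)-2-methylbut-2-enoate | C=C([C@H](CC=C(C)C)OC(=O)/C(C)=C\C)C1=CC(=O)C1=O
F11 | step 11 | chloro-bis(triphenylphosphine) cobaltacyclopentenedione bearing the angelate side chain (trivalent cobalt) | C=C([C@H](CC=C(C)C)OC(=O)/C(C)=C\C)C1=CC(=O)[Co-2](Cl)([P+](c2ccccc2)(c2ccccc2)c2ccccc2)([P+](c2ccccc2)(c2ccccc2)c2ccccc2)C1=O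
F12 | step 11 | chloro(dimethylglyoxime)(pyridine) cobaltacyclopentenedione bearing the angelate side chain (trivalent cobalt) | C=C([C@H](CC=C(C)C)OC(=O)/C(C)=C\C)C1=CC(=O)[Co-3]2(Cl)([n+]3ccccc3)([N+](O)=C(C)C(C)=[N+]2O)C1=O
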